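# Proposed synthesis of CNP0197219.1 (42) by Pauson–Khand annulation of a pantolactone-derived enyne

## Analysis of the target

The target 42 is a C15 tetracycle in which a nortricyclene cage (C1 and C6–C11: cyclopropane C8–C9–C10, one-carbon bridges C1, C7 and C11, apex C6) is fused along C1–C6 to the cyclohexane ring A (C1–C6). The numbering used for every intermediate is: C1 the quaternary carbon carrying C15H2OAc, C2 the ring A CH2, C3 CH(OAc), C4 CH(OH), C5 CMe2, C6 the second quaternary carbon, C7 the cage CH2, C8 and C9 the cyclopropane CH groups next to C7 and C1, C10 the cyclopropane C(CH3), C11 the cage CH(OAc). Of the eight stereocentres (C1, C3, C4, C6, C8, C9, C10, C11) the four cage atoms C6, C8, C9 and C10 depend on one another, so five elements are independent: the sense of the cage, C1, C11, C3 and C4 (3S,4R). On ring A the C15 arm, O3, O4 and the C7 bridge lie on one face and C9 and C11 on the other, so the ring C1–C6–C7–C8–C9 is trans-fused to ring A and C15 and C11 are trans; the C11 acetate points towards the C7 bridge, away from C2. Sensitive features are three acetates beside the free hydroxyl of a cis-diol (acyl migration in base), a cyclopropylcarbinyl acetate at C11 (ionisation in strong acid) and the strained cyclopropane. The difficulty lies in four fully substituted carbons (C1, C5, C6, C10), three of them contiguous with C1 and C6 vicinal quaternary stereocentres inside the cage, and in acylating O3 but not O4. The plan rests on two facts: the five-membered ring C1–C6–C7–C8–C9 shares the C1–C6 bond with ring A and has a quaternary C6, which is the retron of a cyclopentenone made from an alkyne, an alkene and a carbonyl unit, and C3–C6 correspond atom for atom to (R)-pantolactone 1, whose carbinol carbon becomes C4 and whose gem-dimethyl carbon becomes C5.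

## Retrosynthetic reasoning

**C3 acetate and the diol.** Target 42 differs from diol 40 only in the C3 acetate. Cutting this ester last lets O3 and O4 travel as one acetonide from 19 to 39, so they need to be told apart only once. The forward step must acylate the axial O3 and leave the equatorial O4; direct acylation would favour O4, so the cyclic orthoester 41 is opened instead. Diol 40 comes from acetonide 39.

**C11–O bond.** Ketone 35 is the obvious precursor of the C11 acetate of 39, but a hydride can reach C11 only from the open side next to C7. That gives alcohol 36 with the oxygen beside C2, the wrong epimer. The acetate is therefore introduced by substitution with inversion through the cyclopropylcarbinyl cation: 36 is acetylated at C15 (37), sulfonylated (38) and solvolysed to 39. The reduction of 35 also removes the pivalate, which is why that ester protects C15 up to this point.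

**Cyclopropane (C10–C8 and C10–C9).** Both bonds of 35 are cut at once to give diazo ketone 34. The three-membered ring is the most strained element, and a carbene at C10 that is tied to C6 through C11 can form both bonds in one step. Because of this tether the carbene can reach C8=C9 only from the face of the C11 arm, so C8, C9 and C10 follow from C6. The cage is reduced to a bicyclic cyclopentene.

**C10–C11 bond and the C11 arm.** The diazo ketone 34 comes from ethyl ketone 32 by diazo transfer at C10, the only enolisable position. Ketone 32 comes from aldehyde 29 and the ethyl nucleophile 30, which brings C10 and its methyl group. Aldehyde 29 comes from pivalate 27 by unmasking and oxidising C11 (28). Pivalate 27 is the protected form of alcohol 26.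

**C1–C15 bond.** Alcohol 26 is cut at C1–C15 by a [2,3]-sigmatropic transform to stannylmethyl ether 24, made from allylic alcohol 23 and stannane 6. A quaternary C1 must be created next to quaternary C6 with C15 trans to the C11 arm. A sigmatropic shift transfers the carbon suprafacially from O8, so the configuration of the C8 carbinol decides C1 and the double bond arrives at C8=C9, where the cyclopropanation needs it. Alcohol 23 is the 1,2-reduction product of enone 22.

**Key disconnection (C1–C6, C7–C8, C8–C9).** Enone 22 is opened to the 1,7-enyne 19 and a carbonyl ligand of 20. Three skeletal bonds, ring A and the cyclopentenone are formed together, and C6 is set by the resident C3 and C4 centres. The precursor is an acyclic compound with only two stereocentres.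

**C2–C3 bond.** Acetonide 19 comes from alcohol 17 through diol 18. Alcohol 17 is cut between C2 and C3 into the α-silyloxy aldehyde 15 and propargyl bromide 16. The forward addition has to give the 3,4-anti diol, which is the diol of the cis-dioxolane.

**C6=C7, C6–C11 and the chiral pool.** Aldehyde 15 comes from alkene 12 by exchanging the acetonide for silyl ethers (13, 14) and oxidising C3. Alkene 12 comes from ketone 10 and the one-carbon ylide precursor 11 (C7). Ketone 10 comes from aldehyde 4 and the alkoxymethyl donor 7 (C11) through carbinol 9, and 7 is made from 5 and 6. Aldehyde 4 comes from (R)-pantolactone 1 through triol 2 and acetonide 3. This fixes C4 and C5 from the first step.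

## Alternatives that were turned down

**Alternative 1:** Ring A is cut between C3 and C4. The forward key step is a SmI2 pinacol coupling of the cage dialdehyde A2, which closes ring A and gives the cis-diol A1. A1 is the same compound as 40, so both routes would end with the same acylation.
- For it: the diol is made at the very end, no acetonide has to be removed from a molecule carrying the ionisable C11 acetate, and samarium ketyl couplings that close six-membered rings usually give cis-diols. On these points it is at least as strong as the chosen plan.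
- Against it: the coupling must set C3 and C4 together on the face of the C15 arm and an axial C5 methyl, which is the more crowded face, and nothing in A2 enforces that. The C4 aldehyde is neopentyl. A2 already needs the complete cage with both vicinal quaternary carbons, and its absolute configuration would have to come from a separate asymmetric step.
- Comparison: the chosen plan instead takes C4 from pantolactone and uses C3 and C4 to control C6, C8 and C1 in turn. The hard part of alternative 1 (the cage) is not solved by its key step.

**Alternative 2:** The cyclopropane is cut at C9–C8 and C9–C10. In the forward direction the sodium salt of the tosylhydrazone A4 (a ring A aldehyde hydrazone on C1, spiro-linked at C6 to a 2-methylcyclopentenone) gives a diazoalkane that adds across the enone to the pyrazoline A5. Irradiation expels N2 and gives the nortricyclanone A3.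
- For it: two five-membered rings and the cyclopropane come from a simple spiro compound, the C10 methyl and C11 ketone are carried in by a common enone, and A3 has the same C11 ketone as 35, so the later C11 chemistry would be shared.
- Against it: A3 has no oxygen at C3, so the C3 acetate would need a late oxidation of an unactivated CH2 with control of configuration. A4 already contains the vicinal quaternary centres C1 and C6 in the correct relative configuration, so the main problem is only moved. Pyrazoline photolysis can also give alkenes by hydrogen shift.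
- Comparison: it is more step-economical for the cage itself, but the chosen plan reaches the same ketone with O3 and O4 in place and with C1 and C6 made by two stereocontrolled steps.

**Alternative 3:** The C10–C11 bond is cut. Bromine–lithium exchange with t-BuLi on the bromo(methyl)cyclopropane aldehyde A7 gives a cyclopropyllithium that adds to the aldehyde on C6 and closes the cage as the C11 carbinol A6.
- For it: C11 is obtained at the alcohol level without a cyclopropylcarbinyl cation, and cyclopropyllithiums keep their configuration. On this point it is at least as strong as the chosen plan, which needs reduction and solvolysis.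
- Against it: A7 needs bromine on C10 on the face of the C6 arm. This calls for an intermolecular dihalocarbene addition to the C8=C9 alkene from its more hindered face, followed by selective replacement of one bromine by methyl. The exchange must outrun addition of t-BuLi to a free aldehyde. The configuration of the new carbinol depends on the aldehyde rotamer and is not secured.
- Comparison: it would start from the same bicyclic alkene as 26 but needs more steps. The chosen diazo ketone forms both cyclopropane bonds at once, on the only face the tether allows.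

Key step: step 13

Remark on the chemistry: tributyl(iodomethyl)stannane 6, methanesulfonyl azide and 2,2,2-trifluoroethyl trifluoroacetate are taken as purchasable reagents.

## Route

Step 1
Reactants: 1 (R)-pantolactone
Product: 2 (2R)-3,3-dimethylbutane-1,2,4-triol
Conditions: LiAlH4, THF, 0 °C to reflux
Reagents that add atoms: none
Why: Hydride reduction of the lactone to the diol; the carbinol centre (future C4) is not touched.

Step 2
Reactants: 2 (2R)-3,3-dimethylbutane-1,2,4-triol
Product: 3 2-[(4R)-2,2-dimethyl-1,3-dioxolan-4-yl]-2-methylpropan-1-ol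
Conditions: Me2C(OMe)2, acetone, TsOH (cat.), rt
Reagents that add atoms: 2,2-dimethoxypropane, COC(C)(C)OC
Why: Acid-catalysed ketal exchange; an isopropylidene group prefers the five-membered dioxolane on the 1,2-diol (future O3 and O4) over the 1,3-dioxane, which leaves the neopentyl primary alcohol (future C6) free.

Step 3
Reactants: 3 2-[(4R)-2,2-dimethyl-1,3-dioxolan-4-yl]-2-methylpropan-1-ol
Product: 4 2-[(4R)-2,2-dimethyl-1,3-dioxolan-4-yl]-2-methylpropanal
Conditions: Dess–Martin periodinane, pyridine, CH2Cl2, 0 °C to rt
Reagents that add atoms: none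
Why: Dess–Martin oxidation of a primary alcohol; the aldehyde has no α-hydrogen and cannot enolise.

Step 4
Reactants: 5 4-methoxybenzyl alcohol; 6 tributyl(iodomethyl)stannane
Product: 7 tributyl{[(4-methoxybenzyl)oxy]methyl}stannane
Conditions: NaH, THF/DMF, 0 °C to rt
Reagents that add atoms: none
Why: Williamson etherification of the sodium alkoxide with the primary iodide.

Step 5
Reactants: 4 2-[(4R)-2,2-dimethyl-1,3-dioxolan-4-yl]-2-methylpropanal; 7 tributyl{[(4-methoxybenzyl)oxy]methyl}stannane
Product: 9 3-[(4R)-2,2-dimethyl-1,3-dioxolan-4-yl]-1-[(4-methoxybenzyl)oxy]-3-methylbutan-2-ol (both carbinol epimers), via alkoxymethyllithium 8 (not isolated)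
Conditions: n-BuLi, THF, −78 °C; then 4
Reagents that add atoms: none
Why: Tin–lithium exchange gives the α-alkoxymethyllithium 8, which adds to the non-enolisable aldehyde and introduces C11; the new carbinol centre is removed in the next step, so its configuration does not matter.

Step 6
Reactants: 9 3-[(4R)-2,2-dimethyl-1,3-dioxolan-4-yl]-1-[(4-methoxybenzyl)oxy]-3-methylbutan-2-ol
Product: 10 3-[(4R)-2,2-dimethyl-1,3-dioxolan-4-yl]-1-[(4-methoxybenzyl)oxy]-3-methylbutan-2-one
Conditions: Dess–Martin periodinane, pyridine, CH2Cl2, rt
Reagents that add atoms: none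
Why: Dess–Martin oxidation of the secondary alcohol to the C6 ketone; the acetonide and the PMB ether are inert.

Step 7
Reactants: 10 3-[(4R)-2,2-dimethyl-1,3-dioxolan-4-yl]-1-[(4-methoxybenzyl)oxy]-3-methylbutan-2-one; 11 methyltriphenylphosphonium bromide
Product: 12 (4R)-4-(3-{[(4-methoxybenzyl)oxy]methyl}-2-methylbut-3-en-2-yl)-2,2-dimethyl-1,3-dioxolane
Conditions: KOt-Bu, toluene, 0 to 90 °C
Reagents that add atoms: none
Why: Wittig methylenation; the unstabilised ylide at elevated temperature is the usual answer to a ketone flanked by a quaternary carbon, and it creates C6=C7 without a stereochemical issue.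

Step 8
Reactants: 12 (4R)-4-(3-{[(4-methoxybenzyl)oxy]methyl}-2-methylbut-3-en-2-yl)-2,2-dimethyl-1,3-dioxolane
Product: 13 (2R)-4-{[(4-methoxybenzyl)oxy]methyl}-3,3-dimethylpent-4-ene-1,2-diol
Conditions: AcOH/H2O/THF (3:1:1), 40 °C
Reagents that add atoms: none
Why: Mild acid hydrolysis of the terminal dioxolane; the allylic PMB ether and the 1,1-disubstituted alkene tolerate aqueous acetic acid.

Step 9
Reactants: 13 (2R)-4-{[(4-methoxybenzyl)oxy]methyl}-3,3-dimethylpent-4-ene-1,2-diol
Product: 14 (2R)-4-{[(4-methoxybenzyl)oxy]methyl}-3,3-dimethyl-1,2-bis[(triethylsilyl)oxy]pent-4-ene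
Conditions: Et3SiOTf, 2,6-lutidine, CH2Cl2, −78 to 0 °C
Reagents that add atoms: triethylsilyl trifluoromethanesulfonate, CC[Si](CC)(CC)OS(=O)(=O)C(F)(F)F
Why: Silylation with a silyl triflate, which also covers the hindered neopentyl secondary hydroxyl (O4).

Step 10
Reactants: 14 (2R)-4-{[(4-methoxybenzyl)oxy]methyl}-3,3-dimethyl-1,2-bis[(triethylsilyl)oxy]pent-4-ene
Product: 15 (2R)-4-{[(4-methoxybenzyl)oxy]methyl}-3,3-dimethyl-2-[(triethylsilyl)oxy]pent-4-enal
Conditions: (COCl)2, DMSO, CH2Cl2, −78 to −40 °C; then Et3N, −78 °C to rt
Reagents that add atoms: none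
Why: Under Swern conditions the chlorosulfonium salt cleaves a primary triethylsilyl ether and oxidises it to the aldehyde, while the hindered secondary silyl ether stays; the low temperature and the neopentyl α-carbon protect C4 from epimerisation.

Step 11
Reactants: 15 (2R)-4-{[(4-methoxybenzyl)oxy]methyl}-3,3-dimethyl-2-[(triethylsilyl)oxy]pent-4-enal; 16 propargyl bromide
Product: 17 (4S,5R)-7-{[(4-methoxybenzyl)oxy]methyl}-6,6-dimethyl-5-[(triethylsilyl)oxy]oct-7-en-1-yn-4-ol
Conditions: Zn, THF, 0 °C
Reagents that add atoms: none
Why: Barbier propargylation; allenylzinc bromide adds through a cyclic SE2' transition state to give the homopropargylic alcohol. With a non-chelating silyl ether the Cornforth (polar Felkin–Anh) arrangement applies: the C4–O bond lies anti to the carbonyl, the tert-alkyl group shields one face and the nucleophile passes the C4 hydrogen, which should give the 3,4-anti (3S) alcohol.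

Step 12
Reactants: 17 (4S,5R)-7-{[(4-methoxybenzyl)oxy]methyl}-6,6-dimethyl-5-[(triethylsilyl)oxy]oct-7-en-1-yn-4-ol
Product: 19 (4S,5R)-5-(3-{[(4-methoxybenzyl)oxy]methyl}-2-methylbut-3-en-2-yl)-2,2-dimethyl-4-(prop-2-yn-1-yl)-1,3-dioxolane, via diol 18 (not isolated)
Conditions: CSA (cat.), MeOH, 0 °C to rt; then Me2C(OMe)2, acetone, rt
Reagents that add atoms: 2,2-dimethoxypropane, COC(C)(C)OC
Why: Acid methanolysis of the silyl ether followed by ketalisation of the anti-diol 18 to the cis-dioxolane, which is the enyne for the key step with a PMB ether on O11.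

Step 13
Reactants: 19 (4S,5R)-5-(3-{[(4-methoxybenzyl)oxy]methyl}-2-methylbut-3-en-2-yl)-2,2-dimethyl-4-(prop-2-yn-1-yl)-1,3-dioxolane; 20 Co2(CO)8
Product: 22 tricyclic enone (ring A with the 3S,4R acetonide fused at C1–C6 to the cyclopentenone C8(=O)–C9=C1; C6 bears C11H2OPMB trans to the acetonide oxygens), via alkyne–Co2(CO)6 complex 21 (not isolated)
Conditions: Co2(CO)8, CH2Cl2, rt; then N-methylmorpholine N-oxide, CH2Cl2, 0 °C to rt
Reagents that add atoms: none
Why: Co2(CO)8 20 converts the alkyne of 19 into the alkyne–Co2(CO)6 complex 21; the N-oxide removes a carbonyl ligand, the C6=C7 alkene binds and inserts into the Co–C1 bond (C1–C6), a carbonyl ligand inserts into the Co–C7 bond (C7–C8), and reductive elimination joins C8 to C9 and releases the enone. The closest known reaction type is the intramolecular Pauson–Khand reaction of 1,7-enynes with a 1,1-disubstituted alkene, which gives bicyclo[4.3.0]nonenones with an angular quaternary carbon. Ring A closes in the 6-exo mode with respect to both the alkyne and the alkene (C9 and C7 stay outside the ring) by C1–C6 bond formation, and the cyclopentenone closes through the carbonyl carbon C8 by migratory insertion and reductive elimination. The gem-dimethyl group at C5 and the cis-dioxolane restrict the tether and should favour ring closure over alkyne oligomerisation. C6 is the only new stereocentre and is controlled by C3 and C4: because C7 must end in the plane of the cyclopentenone it is equatorial on the forming ring A and the C11 arm is axial, and of the two chair-like arrangements the one with this arm on the face away from O3 and O4 avoids a syn-axial contact between the arm and an axial O4 with its acetal carbon. That arrangement places C7 cis to O4, as the target requires. The step therefore needs this facial selectivity; the favoured arrangement pays for it with a syn-axial contact between one C5 methyl and O3, so the preference may be modest and the two C6 epimers are to be separated at this stage. The PMB ether and the acetonide are inert to the cobalt carbonyl and the N-oxide.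

Step 14
Reactants: 22 tricyclic enone
Product: 23 allylic alcohol (C8–OH on the cyclopentene face of C5, opposite to the C11 arm; C9=C1)
Conditions: NaBH4, CeCl3·7H2O, MeOH, −78 °C
Reagents that add atoms: none
Why: Luche 1,2-reduction of the enone; hydride is expected to reach C8 from the face of the C11H2OPMB arm, away from the quaternary C5 with its two methyl groups, which puts the hydroxyl on the C5 face.

Step 15
Reactants: 23 allylic alcohol; 6 tributyl(iodomethyl)stannane
Product: 24 C8 (tributylstannyl)methyl ether of 23
Conditions: KH, 18-crown-6 (cat.), THF, 0 °C to rt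
Reagents that add atoms: none
Why: Williamson etherification of the potassium alkoxide with the primary iodide; C8 keeps its configuration.

Step 16
Reactants: 24 C8 (tributylstannyl)methyl ether
Product: 26 homoallylic alcohol (C15H2OH on C1 cis to C5 and trans to the C11 arm; C8=C9), via lithiomethyl ether 25 (not isolated)
Conditions: n-BuLi, THF, −78 to −20 °C
Reagents that add atoms: none
Why: Still–Wittig [2,3]-sigmatropic rearrangement; tin–lithium exchange gives the α-alkoxymethyllithium 25, whose carbon moves suprafacially from O8 to C1 while the double bond shifts to C8=C9. The C8 configuration therefore sets C1, giving the trans relationship of C15 and the C11 arm that a conjugate addition to 22 would not be expected to give.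

Step 17
Reactants: 26 homoallylic alcohol
Product: 27 C15 pivalate of 26
Conditions: t-BuCOCl, pyridine, DMAP (cat.), CH2Cl2, rt
Reagents that add atoms: pivaloyl chloride, CC(C)(C)C(Cl)=O
Why: Acylation of the neopentyl primary alcohol; the pivalate has no α-hydrogen and resists the organometallic and amide-base steps that follow.

Step 18
Reactants: 27 C15 pivalate
Product: 28 C11 primary alcohol (C15 pivalate, acetonide, C8=C9)
Conditions: DDQ, CH2Cl2/pH 7 buffer, 0 °C
Reagents that add atoms: none
Why: Oxidative cleavage of the PMB ether through the benzylic oxocarbenium ion; the pivalate, the acetonide and the isolated alkene are inert.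

Step 19
Reactants: 28 C11 primary alcohol
Product: 29 C11 aldehyde on C6
Conditions: Dess–Martin periodinane, pyridine, CH2Cl2, rt
Reagents that add atoms: none
Why: Dess–Martin oxidation; the aldehyde sits on a quaternary carbon and cannot enolise.

Step 20
Reactants: 29 C11 aldehyde; 30 EtMgBr
Product: 31 C11 secondary alcohol C6–CH(OH)CH2CH3 (both C11 epimers)
Conditions: CeCl3, THF, −78 °C
Reagents that add atoms: none
Why: Organocerium addition to a hindered, non-enolisable aldehyde; the low basicity of EtCeCl2 and the absence of β-hydride reduction favour 1,2-addition, and the pivalate is not attacked at −78 °C. Both C11 epimers are oxidised in the next step.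

Step 21
Reactants: 31 C11 secondary alcohol
Product: 32 ethyl ketone C6–C11(=O)–C10H2–CH3
Conditions: Dess–Martin periodinane, pyridine, CH2Cl2, rt
Reagents that add atoms: none
Why: Dess–Martin oxidation of the secondary alcohol to the ketone.

Step 22
Reactants: 32 ethyl ketone
Product: 34 α-diazo ketone C6–C11(=O)–C10(=N2)–CH3, via trifluoroacetyl ketone 33 (not isolated)
Conditions: LiN(SiMe3)2, THF, −78 °C; CF3CO2CH2CF3; then MsN3, Et3N, H2O, MeCN, rt
Reagents that add atoms: 2,2,2-trifluoroethyl trifluoroacetate, FC(F)(F)COC(=O)C(F)(F)F; methanesulfonyl azide, CS(=O)(=O)N=[N+]=[N-]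
Why: Detrifluoroacetylative (Regitz-type deacylative) diazo transfer; the only possible enolate, towards C10, is trifluoroacetylated to 33, and the sulfonyl azide delivers N2 with loss of the activating acyl group.

Step 23
Reactants: 34 α-diazo ketone
Product: 35 nortricyclanone (C11 ketone, C10 methyl, C15 pivalate, acetonide)
Conditions: Cu(acac)2 (5 mol %), toluene, 100 °C, slow addition
Reagents that add atoms: none
Why: Copper-catalysed intramolecular cyclopropanation of C8=C9 by the ketocarbenoid at C10, the known route from cyclopent-3-enyl diazo ketones to nortricyclanones. The carbene is tied to C6 through C11 and can only add from the face of that arm, which sets C8, C9 and C10 together; copper is preferred to dirhodium carboxylates to limit 1,2-hydride shift from the methyl group.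

Step 24
Reactants: 35 nortricyclanone
Product: 36 diol (C15H2OH; C11–OH on the side of C2, the epimer opposite to the target)
Conditions: LiAlH4, THF, 0 °C to rt
Reagents that add atoms: none
Why: Hydride adds to C11 from the open side next to C7, so the hydroxyl ends beside ring A; the same reagent cleaves the pivalate reductively.

Step 25
Reactants: 36 diol
Product: 37 C15 acetate with free C11–OH
Conditions: Ac2O, pyridine, CH2Cl2, 0 °C
Reagents that add atoms: acetic anhydride, CC(=O)OC(C)=O
Why: Selective acetylation of the primary alcohol; the C11 hydroxyl lies between two quaternary carbons and against C2 and should not react without a nucleophilic catalyst.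

Step 26
Reactants: 37 C15 acetate with free C11–OH
Product: 39 C11,C15-diacetate acetonide (C11–OAc towards C7, as in the target), via mesylate 38 (not isolated)
Conditions: MsCl, Et3N, CH2Cl2, −30 °C; then KOAc, AcOH, 50 °C
Reagents that add atoms: methanesulfonyl chloride, CS(Cl)(=O)=O; potassium acetate, CC(=O)[O-].[K+]
Why: Sulfonylation and buffered acetolysis (SN1); the mesylate ionises to the bisected cyclopropylcarbinyl (nortricyclyl) cation stabilised by the two cyclopropane bonds at C10, and acetate should add from the open side next to C7, giving the inverted and thermodynamically preferred acetate.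

Step 27
Reactants: 39 C11,C15-diacetate acetonide
Product: 40 C3,C4-diol (3-deacetyl target)
Conditions: 80% aq. AcOH, 40 °C
Reagents that add atoms: none
Why: Mild acid hydrolysis of the acetonide; the acetates survive, and reversible ionisation at C11 in this medium can only return the same acetate.

Step 28
Reactants: 40 C3,C4-diol
Product: 42 CNP0197219.1 (C3,C11,C15-triacetate with free C4–OH), via cyclic orthoacetate 41 (not isolated)
Conditions: MeC(OMe)3, PPTS (cat.), CH2Cl2, rt; then 80% aq. AcOH, rt
Reagents that add atoms: trimethyl orthoacetate, CC(OC)(OC)OC; water, O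
Why: Cyclic orthoester formation on the cis-diol and mild acid opening, which as a rule gives the axial ester and the equatorial alcohol; in the chair that the cage allows ring A, O3 is axial and O4 equatorial, so the acetate is expected on O3 without base that could move it.

## Compound list

1 | (R)-pantolactone [(3R)-3-hydroxy-4,4-dimethyloxolan-2-one] | CC1(C)COC(=O)[C@@H]1O | starting material
2 | (2R)-3,3-dimethylbutane-1,2,4-triol | OC[C@H](O)C(C)(C)CO | intermediate
3 | 2-[(4R)-2,2-dimethyl-1,3-dioxolan-4-yl]-2-methylpropan-1-ol | OCC(C)(C)[C@@H]1COC(C)(C)O1 | intermediate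
4 | 2-[(4R)-2,2-dimethyl-1,3-dioxolan-4-yl]-2-methylpropanal | O=CC(C)(C)[C@@H]1COC(C)(C)O1 | intermediate
5 | 4-methoxybenzyl alcohol | OCc1ccc(OC)cc1 | starting material
6 | tributyl(iodomethyl)stannane | CCCC[Sn](CCCC)(CCCC)CI | starting material
7 | tributyl{[(4-methoxybenzyl)oxy]methyl}stannane | CCCC[Sn](CCCC)(CCCC)COCc1ccc(OC)cc1 | intermediate
8 | {[(4-methoxybenzyl)oxy]methyl}lithium | [Li]COCc1ccc(OC)cc1 | intermediate
9 | 3-[(4R)-2,2-dimethyl-1,3-dioxolan-4-yl]-1-[(4-methoxybenzyl)oxy]-3-methylbutan-2-ol, both C2 epimers | COc1ccc(COCC(O)C(C)(C)[C@@H]2COC(C)(C)O2)cc1 | intermediate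
10 | 3-[(4R)-2,2-dimethyl-1,3-dioxolan-4-yl]-1-[(4-methoxybenzyl)oxy]-3-methylbutan-2-one | COc1ccc(COCC(=O)C(C)(C)[C@@H]2COC(C)(C)O2)cc1 | intermediate
11 | methyltriphenylphosphonium bromide | C[P+](c1ccccc1)(c1ccccc1)c1ccccc1.[Br-] | starting material
12 | (4R)-4-(3-{[(4-methoxybenzyl)oxy]methyl}-2-methylbut-3-en-2-yl)-2,2-dimethyl-1,3-dioxolane | COc1ccc(COCC(=C)C(C)(C)[C@@H]2COC(C)(C)O2)cc1 | intermediate
13 | (2R)-4-{[(4-methoxybenzyl)oxy]methyl}-3,3-dimethylpent-4-ene-1,2-diol | COc1ccc(COCC(=C)C(C)(C)[C@@H](O)CO)cc1 | intermediate
14 | (2R)-4-{[(4-methoxybenzyl)oxy]methyl}-3,3-dimethyl-1,2-bis[(triethylsilyl)oxy]pent-4-ene | COc1ccc(COCC(=C)C(C)(C)[C@@H](O[Si](CC)(CC)CC)CO[Si](CC)(CC)CC)cc1 | intermediate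
15 | (2R)-4-{[(4-methoxybenzyl)oxy]methyl}-3,3-dimethyl-2-[(triethylsilyl)oxy]pent-4-enal | COc1ccc(COCC(=C)C(C)(C)[C@@H](O[Si](CC)(CC)CC)C=O)cc1 | intermediate
16 | propargyl bromide (3-bromoprop-1-yne) | BrCC#C | starting material
17 | (4S,5R)-7-{[(4-methoxybenzyl)oxy]methyl}-6,6-dimethyl-5-[(triethylsilyl)oxy]oct-7-en-1-yn-4-ol | COc1ccc(COCC(=C)C(C)(C)[C@@H](O[Si](CC)(CC)CC)[C@@H](O)CC#C)cc1 | intermediate
18 | (4S,5R)-7-{[(4-methoxybenzyl)oxy]methyl}-6,6-dimethyloct-7-en-1-yne-4,5-diol | COc1ccc(COCC(=C)C(C)(C)[C@@H](O)[C@@H](O)CC#C)cc1 | intermediate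
19 | (4S,5R)-5-(3-{[(4-methoxybenzyl)oxy]methyl}-2-methylbut-3-en-2-yl)-2,2-dimethyl-4-(prop-2-yn-1-yl)-1,3-dioxolane (cis-dioxolane; acetonide-protected oct-1-en-7-yne) | C#CC[C@@H]1OC(C)(C)O[C@@H]1C(C)(C)C(=C)COCc2ccc(OC)cc2 | intermediate
20 | Co2(CO)8, dicobalt octacarbonyl | O=C=[Co](=C=O)(=C=O)(=C=O)[Co](=C=O)(=C=O)(=C=O)=C=O | starting material
21 | alkyne–Co2(CO)6 complex of 19 (C1 and C9 bridging the two cobalt atoms) | [CH]12[Co]3(=C=O)(=C=O)(=C=O)[Co]1(=C=O)(=C=O)(=C=O)C23C[C@@H]4OC(C)(C)O[C@@H]4C(C)(C)C(=C)COCc5ccc(OC)cc5 | intermediate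
22 | tricyclic enone: ring A (C1–C6) with (3S,4R) cis-acetonide and C5 gem-dimethyl, fused at C1–C6 to the cyclopentenone C6–C7H2–C8(=O)–C9H=C1; C6 bears C7 on the ring A face of O3/O4 and C11H2OPMB on the opposite face | O=C1C=C2C[C@@H]3OC(C)(C)O[C@@H]3C(C)(C)[C@]2(COCc4ccc(OC)cc4)C1 | intermediate
23 | allylic alcohol of 22: C8–OH on the cyclopentene face of C5, trans to the C11 arm | O[C@@H]1C=C2C[C@@H]3OC(C)(C)O[C@@H]3C(C)(C)[C@]2(COCc4ccc(OC)cc4)C1 | intermediate
24 | C8 (tributylstannyl)methyl ether of 23 | CCCC[Sn](CCCC)(CCCC)CO[C@@H]1C=C2C[C@@H]3OC(C)(C)O[C@@H]3C(C)(C)[C@]2(COCc4ccc(OC)cc4)C1 | intermediate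
25 | C8 lithiomethyl ether of 23 | [Li]CO[C@@H]1C=C2C[C@@H]3OC(C)(C)O[C@@H]3C(C)(C)[C@]2(COCc4ccc(OC)cc4)C1 | intermediate
26 | homoallylic alcohol: ring A fused trans at C1–C6 to the cyclopentene C6–C7H2–C8H=C9H–C1; C1 bears C15H2OH on the ring A face of O3/O4, C6 bears C11H2OPMB on the opposite face | OC[C@]12C[C@@H]3OC(C)(C)O[C@@H]3C(C)(C)[C@]1(COCc4ccc(OC)cc4)CC=C2 | intermediate
27 | C15 pivalate of 26 | CC(C)(C)C(=O)OC[C@]12C[C@@H]3OC(C)(C)O[C@@H]3C(C)(C)[C@]1(COCc4ccc(OC)cc4)CC=C2 | intermediate
28 | C11 primary alcohol (PMB removed from 27) | CC(C)(C)C(=O)OC[C@]12C[C@@H]3OC(C)(C)O[C@@H]3C(C)(C)[C@]1(CO)CC=C2 | intermediate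
29 | C11 aldehyde on C6 | CC(C)(C)C(=O)OC[C@]12C[C@@H]3OC(C)(C)O[C@@H]3C(C)(C)[C@]1(C=O)CC=C2 | intermediate
30 | EtMgBr, ethylmagnesium bromide | CC[Mg]Br | starting material
31 | C11 secondary alcohol C6–CH(OH)CH2CH3, both C11 epimers | CC(C)(C)C(=O)OC[C@]12C[C@@H]3OC(C)(C)O[C@@H]3C(C)(C)[C@]1(C(O)CC)CC=C2 | intermediate
32 | ethyl ketone C6–C11(=O)–C10H2–CH3 | CC(C)(C)C(=O)OC[C@]12C[C@@H]3OC(C)(C)O[C@@H]3C(C)(C)[C@]1(C(=O)CC)CC=C2 | intermediate
33 | C10 trifluoroacetyl derivative of 32 (C10 epimers) | CC(C)(C)C(=O)OC[C@]12C[C@@H]3OC(C)(C)O[C@@H]3C(C)(C)[C@]1(C(=O)C(C)C(=O)C(F)(F)F)CC=C2 | intermediate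
34 | α-diazo ketone C6–C11(=O)–C10(=N2)–CH3 | CC(C)(C)C(=O)OC[C@]12C[C@@H]3OC(C)(C)O[C@@H]3C(C)(C)[C@]1(C(=O)C(C)=[N+]=[N-])CC=C2 | intermediate
35 | nortricyclanone: full cage with C11 ketone, C10 methyl, C15 pivalate, (3S,4R) acetonide | CC(C)(C)C(=O)OC[C@]12C[C@@H]4OC(C)(C)O[C@@H]4C(C)(C)[C@]13C[C@@H]1[C@H]2[C@]1(C)C3=O | intermediate
36 | cage diol: C15H2OH and C11–OH, the C11 oxygen on the side of C2 (11-epi) | OC[C@]12C[C@@H]4OC(C)(C)O[C@@H]4C(C)(C)[C@]13C[C@@H]1[C@H]2[C@]1(C)[C@@H]3O | intermediate
37 | C15 acetate of 36 with free 11-epi hydroxyl | CC(=O)OC[C@]12C[C@@H]4OC(C)(C)O[C@@H]4C(C)(C)[C@]13C[C@@H]1[C@H]2[C@]1(C)[C@@H]3O | intermediate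
38 | C11 mesylate of 37 | CC(=O)OC[C@]12C[C@@H]4OC(C)(C)O[C@@H]4C(C)(C)[C@]13C[C@@H]1[C@H]2[C@]1(C)[C@@H]3OS(C)(=O)=O | intermediate
39 | C11,C15-diacetate acetonide, C11–OAc towards the C7 bridge | CC(=O)OC[C@]12C[C@@H]4OC(C)(C)O[C@@H]4C(C)(C)[C@]13C[C@@H]1[C@H]2[C@]1(C)[C@H]3OC(C)=O | intermediate
40 | (3S,4R)-C3,C4-diol with C11 and C15 acetates (3-deacetyl target) | CC(=O)OC[C@]12C[C@H](O)[C@H](O)C(C)(C)[C@]13C[C@@H]1[C@H]2[C@]1(C)[C@H]3OC(C)=O | intermediate
41 | cyclic methyl orthoacetate of 40 across O3 and O4 (orthoester carbon as a mixture) | CC(=O)OC[C@]12C[C@@H]4OC(C)(OC)O[C@@H]4C(C)(C)[C@]13C[C@@H]1[C@H]2[C@]1(C)[C@H]3OC(C)=O | intermediate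
42 | CNP0197219.1: nortricyclene-fused ring A with C3–OAc, C4–OH (3S,4R), C5 gem-dimethyl, C10 methyl, C11–OAc and C15H2OAc | CC(=O)OC[C@]12C[C@H](OC(C)=O)[C@H](O)C(C)(C)[C@]13C[C@@H]1[C@H]2[C@]1(C)[C@H]3OC(C)=O | target

## Step count and least certain steps

Total step count: 28. Longest linear sequence: 27 steps (1 to 42 through steps 1–3 and 5–28; step 4 is a one-step side branch).

**Step 13 (key step).** Two processes may fail. The first is slow insertion of the hindered alkene, which is 1,1-disubstituted and flanked by the C5 quaternary carbon, so that the alkyne complex decomposes or oligomerises before ring closure. The second is poor facial selectivity at C6, because the two chair-like arrangements differ only in which syn-axial contact they accept. The fallback replaces the one-flask cobalt reaction by a stepwise early-metal sequence. It sets out from 19, which is silylated at C9 (n-BuLi, Me3SiCl) to the C9-trimethylsilyl enyne F1. Oxidative cyclisation with Cp2ZrBu2 (from Cp2ZrCl2 and n-BuLi) gives the zirconacyclopentene F2, in which C1–C6 is formed at a single metal centre with a different transition-state geometry. Carbonylation under CO gives the α-silyl enone F3, and protodesilylation with tetrabutylammonium fluoride in wet THF returns to 22.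

**Step 16.** The C15 carbon must bond to C1 on the face that carries an axial C5 methyl and O3. The [2,3] shift may therefore be slow, so that a [1,2] shift or simple protonation of the lithiomethyl ether takes over. The fallback sets out from 23 and avoids the organolithium. Heating with N,N-dimethylformamide dimethyl acetal in xylene gives the alkoxy(amino)carbene, whose thermal [2,3]-sigmatropic rearrangement (also suprafacial) gives the C1 N,N-dimethylcarboxamide F4. Reduction with LiH2NBH3 gives the primary alcohol and returns to 26.

**Step 26.** The cyclopropylcarbinyl cation may be captured at C8 or C9 with opening of the cyclopropane to homoallylic acetates. It may also be captured with retention, or lose a proton. The fallback avoids the cation and uses the fact that the target configuration at C11 is the more stable one. It sets out from 35, which is reduced under equilibrating Meerwein–Ponndorf–Verley conditions (Al(Oi-Pr)3, i-PrOH, a little acetone, toluene, reflux) to the thermodynamic C11 alcohol F5, with the oxygen towards C7 and the pivalate kept. LiAlH4 cleaves the pivalate to the diol F6, and Ac2O with DMAP acetylates both hydroxyls and returns to 39.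

**Step 14.** The control is 1,3-induction from a quaternary carbon with two different substituents, so hydride delivery may show poor facial selectivity or the opposite sense. The fallback corrects C8 by substitution instead of by addition. It sets out from 22, and the C8-epimeric alcohol F7 from the reduction is inverted under Mitsunobu conditions (4-nitrobenzoic acid, PPh3, diisopropyl azodicarboxylate) to the 4-nitrobenzoate F8. Methanolysis (K2CO3, MeOH) returns to 23.

**Step 11.** The tert-alkyl group on C4 competes with the silyloxy group for the position anti to the nucleophile, which may erode or reverse the anti selectivity. The fallback sets out from 15. The separated (4R,5R) alcohol F9, which is the C3 epimer, is inverted by a Mitsunobu reaction with 4-nitrobenzoic acid to the 4-nitrobenzoate F10. Methanolysis (K2CO3, MeOH) returns to 17.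

**Step 28.** If ring A leaves the chair, the orthoester may open towards O4, and the acetyl group may also migrate between the cis oxygens. The fallback differentiates the two hydroxyls by protection. It sets out from 40. Silylation with Et3SiCl and imidazole at low temperature should take the equatorial O4 and give the C4 triethylsilyl ether F11. Ac2O with DMAP then acetylates O3 to give F12, and HF·pyridine removes the silyl group under non-basic conditions and arrives at 42.

## Further compounds

F1 | step 13 | C9-trimethylsilyl enyne (19 with Me3Si on the alkyne terminus) | C[Si](C)(C)C#CC[C@@H]1OC(C)(C)O[C@@H]1C(C)(C)C(=C)COCc2ccc(OC)cc2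
F2 | step 13 | zirconacyclopentene: Cp2Zr bonded to C7 and C9, C9(SiMe3)=C1, C1–C6 formed | C[Si](C)(C)C1=C2C[C@@H]3OC(C)(C)O[C@@H]3C(C)(C)[C@]2(COCc4ccc(OC)cc4)C[Zr]1(C5C=CC=C5)C6C=CC=C6
F3 | step 13 | C9-trimethylsilyl derivative of enone 22 | O=C1C([Si](C)(C)C)=C2C[C@@H]3OC(C)(C)O[C@@H]3C(C)(C)[C@]2(COCc4ccc(OC)cc4)C1
F4 | step 16 | C1 N,N-dimethylcarboxamide (amide carbon = C15) of the C8=C9 cyclopentene | CN(C)C(=O)[C@]12C[C@@H]3OC(C)(C)O[C@@H]3C(C)(C)[C@]1(COCc4ccc(OC)cc4)CC=C2
F5 | step 26 | cage C11 alcohol with the oxygen towards C7, C15 pivalate, acetonide | CC(C)(C)C(=O)OC[C@]12C[C@@H]4OC(C)(C)O[C@@H]4C(C)(C)[C@]13C[C@@H]1[C@H]2[C@]1(C)[C@H]3O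
F6 | step 26 | cage diol with C15H2OH and C11–OH towards C7, acetonide | OC[C@]12C[C@@H]4OC(C)(C)O[C@@H]4C(C)(C)[C@]13C[C@@H]1[C@H]2[C@]1(C)[C@H]3O
F7 | step 14 | C8 epimer of allylic alcohol 23 (C8–OH on the face of the C11 arm) | O[C@H]1C=C2C[C@@H]3OC(C)(C)O[C@@H]3C(C)(C)[C@]2(COCc4ccc(OC)cc4)C1
F8 | step 14 | C8 4-nitrobenzoate with the configuration of 23 | O=C(O[C@@H]1C=C2C[C@@H]3OC(C)(C)O[C@@H]3C(C)(C)[C@]2(COCc4ccc(OC)cc4)C1)c5ccc(cc5)[N+](=O)[O-]
F9 | step 11 | (4R,5R)-7-{[(4-methoxybenzyl)oxy]methyl}-6,6-dimethyl-5-[(triethylsilyl)oxy]oct-7-en-1-yn-4-ol | COc1ccc(COCC(=C)C(C)(C)[C@@H](O[Si](CC)(CC)CC)[C@H](O)CC#C)cc1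
F10 | step 11 | (4S,5R) 4-nitrobenzoate of alcohol 17 | COc1ccc(COCC(=C)C(C)(C)[C@@H](O[Si](CC)(CC)CC)[C@@H](OC(=O)c2ccc(cc2)[N+](=O)[O-])CC#C)cc1
F11 | step 28 | C4 triethylsilyl ether of diol 40 | CC(=O)OC[C@]12C[C@H](O)[C@H](O[Si](CC)(CC)CC)C(C)(C)[C@]13C[C@@H]1[C@H]2[C@]1(C)[C@H]3OC(C)=O
F12 | step 28 | C3 acetate C4 triethylsilyl ether (silylated target) | CC(=O)OC[C@]12C[C@H](OC(C)=O)[C@H](O[Si](CC)(CC)CC)C(C)(C)[C@]13C[C@@H]1[C@H]2[C@]1(C)[C@H]3OC(C)=O
A1 | alternative 1 | C3,C4-cis-diol with C11 and C15 acetates (same compound as 40) | CC(=O)OC[C@]12C[C@H](O)[C@H](O)C(C)(C)[C@]13C[C@@H]1[C@H]2[C@]1(C)[C@H]3OC(C)=O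
A2 | alternative 1 | cage dialdehyde: C1 bears CH2CHO (C2, C3), C6 bears CMe2CHO (C5, C4), C11 and C15 acetates | CC(=O)OC[C@]1(CC=O)[C@]2(C(C)(C)C=O)C[C@@H]3[C@H]1[C@]3(C)[C@H]2OC(C)=O
A3 | alternative 2 | nortricyclanone with C11 ketone, C4 and C15 tert-butyldimethylsilyl ethers, no oxygen at C3 | CC(C)(C)[Si](C)(C)OC[C@]12CC[C@H](O[Si](C)(C)C(C)(C)C)C(C)(C)[C@]13C[C@@H]1[C@H]2[C@]1(C)C3=O
A4 | alternative 2 | spiro enone tosylhydrazone: C9 aldehyde tosylhydrazone on C1, C6 spiro to 2-methylcyclopent-2-enone (C7, C8=C10, C11=O) | CC(C)(C)[Si](C)(C)OC[C@]1(C=NNS(=O)(=O)c2ccc(C)cc2)CC[C@H](O[Si](C)(C)C(C)(C)C)C(C)(C)[C@]13CC=C(C)C3=O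
A5 | alternative 2 | 1-pyrazoline from addition of the C9 diazo group across C8=C10 | CC(C)(C)[Si](C)(C)OC[C@]12CC[C@H](O[Si](C)(C)C(C)(C)C)C(C)(C)[C@]13C[C@@H]1[C@H]2N=N[C@]1(C)C3=O
A6 | alternative 3 | nortricyclene C11 alcohol with ring A acetonide and C15 silyl ether | CC(C)(C)[Si](C)(C)OC[C@]12C[C@@H]4OC(C)(C)O[C@@H]4C(C)(C)[C@]13C[C@@H]1[C@H]2[C@]1(C)[C@H]3O
A7 | alternative 3 | bromo(methyl)cyclopropane aldehyde: C10 bears Br (towards C6) and CH3, C6 bears CHO | CC(C)(C)[Si](C)(C)OC[C@]12C[C@@H]4OC(C)(C)O[C@@H]4C(C)(C)[C@]1(C=O)C[C@@H]3[C@H]2[C@]3(C)Br
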